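**Retrosynthetic overview**

1. Numbering used below: ring carbons C1 (bears the side chain), C2 (CH2), C3/C4 (ring epoxide, C4 carries the methyl C15), C5 (angelate), C6 (acetate); side chain C7(=C14H2)–C8(angelate)–C9–C10/C11 (epoxide).
2. Late stage: side-chain epoxide by catalyst-controlled Shi epoxidation of C10=C11, both angelates by one double esterification of a C5,C8-diol, ring epoxide by hydroxyl-directed epoxidation of a carveol-type C5 allylic alcohol.
3. Key disconnection: the C5–C6 bond of the only carbocycle. The enabling feature is the vicinal dioxygenated C5–C6 edge of the six-membered ring whose neighbour C4 bears a one-carbon branch (C15). This is the retron of a 2-substituted γ-oxyallyl metal adding to an aldehyde, so the ring is closed by CrCl2/Et3SiCl reductive coupling of a 2-methylene aldehyde (C4=C15, C5) onto the C6 aldehyde of an acyclic dialdehyde with only two stereocenters.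
4. The exocyclic C4=C15 alkene left by that closure is moved into the ring at the C5 ketone level (oxidation, isomerisation, Luche reduction), which also sets C5.
5. The dialdehyde comes from an Evans allylation (C1), two aldehyde α-methylenations (C14, C15), a Brown allylation (C8) and a cross-metathesis (C10=C11). Order of ring formation: carbocycle (step 13), ring epoxide (step 18), side-chain epoxide (step 21).

Key step: step 13

Remark on the chemistry: (−)-B-allyldiisopinocampheylborane, the L-fructose-derived Shi ketone and angelic acid are taken as purchasable reagents; the C5 configuration created in step 13 is not needed later because C5 passes through a ketone.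

**Route**

Step 1
Reactants: 1 (R)-4-benzyl-1,3-oxazolidin-2-one; 2 ethyl 6-chloro-6-oxohexanoate
Product: 3 ethyl 6-[(4R)-4-benzyl-2-oxo-1,3-oxazolidin-3-yl]-6-oxohexanoate
Conditions: n-BuLi, THF, −78 °C; then 2, −78 → 0 °C
Reagents that add atoms: none
Why: N-acylation of the lithiated Evans oxazolidinone by the acid chloride should give the imide, and no stereocenter is formed.

Step 2
Reactants: 3 ethyl 6-[(4R)-4-benzyl-2-oxo-1,3-oxazolidin-3-yl]-6-oxohexanoate
Product: 4 ethyl (5S)-5-{[(4R)-4-benzyl-2-oxo-1,3-oxazolidin-3-yl]carbonyl}oct-7-enoate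
Conditions: NaN(SiMe3)2, THF, −78 °C; allyl iodide, −78 → −45 °C
Reagents that add atoms: allyl iodide, C=CCI
Why: Evans asymmetric alkylation, in which the chelated (Z)-sodium enolate of the imide (more acidic than the ethyl ester, and too cold for Dieckmann closure) is allylated on the face opposite the benzyl group of the (R)-auxiliary, should set ring carbon C1 as (S).

Step 3
Reactants: 4 ethyl (5S)-5-{[(4R)-4-benzyl-2-oxo-1,3-oxazolidin-3-yl]carbonyl}oct-7-enoate
Product: 5 ethyl (5S)-5-(hydroxymethyl)oct-7-enoate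
Conditions: LiBH4, MeOH (1 equiv), THF, 0 °C
Reagents that add atoms: none
Why: Reductive removal of the auxiliary with LiBH4 should reduce the activated imide carbonyl faster than the ethyl ester and leaves the stereocenter untouched.

Step 4
Reactants: 5 ethyl (5S)-5-(hydroxymethyl)oct-7-enoate
Product: 6 ethyl (5S)-5-{[(triethylsilyl)oxy]methyl}oct-7-enoate
Conditions: Et3SiCl, imidazole, CH2Cl2, 0 °C
Reagents that add atoms: chlorotriethylsilane, CC[Si](Cl)(CC)CC
Why: Silylation of the primary alcohol as a triethylsilyl ether, chosen because a primary TES ether can later be oxidised directly under Swern conditions.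

Step 5
Reactants: 6 ethyl (5S)-5-{[(triethylsilyl)oxy]methyl}oct-7-enoate
Product: 7 ethyl (5S)-7-oxo-5-{[(triethylsilyl)oxy]methyl}heptanoate
Conditions: O3, CH2Cl2, −78 °C; then Me2S, −78 °C → rt
Reagents that add atoms: ozone, [O-][O+]=O
Why: Ozonolysis with reductive work-up cleaves the only alkene to the aldehyde C8 without touching the stereocenter.

Step 6
Reactants: 7 ethyl (5S)-7-oxo-5-{[(triethylsilyl)oxy]methyl}heptanoate
Product: 8 ethyl (5S)-6-formyl-5-{[(triethylsilyl)oxy]methyl}hept-6-enoate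
Conditions: 37% aq. CH2O, pyrrolidine (10 mol%), 4-(dimethylamino)benzoic acid (20 mol%), CH2Cl2, 40 °C
Reagents that add atoms: formaldehyde, C=O
Why: Amine-catalysed Mannich condensation and elimination (α-methylenation of an aldehyde) installs the methylene C14 on C7, and the adjacent stereocenter cannot be enolised through the new enal.

Step 7
Reactants: 8 ethyl (5S)-6-formyl-5-{[(triethylsilyl)oxy]methyl}hept-6-enoate
Product: 9 ethyl (5S,7S)-7-hydroxy-6-methylidene-5-{[(triethylsilyl)oxy]methyl}dec-9-enoate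
Conditions: (−)-Ipc2B(allyl), Et2O, −78 °C; then NaBO3·4H2O, THF/H2O, rt
Reagents that add atoms: (−)-B-allyldiisopinocampheylborane (from (+)-α-pinene), C=CCB([C@@H]1C[C@@H]2C[C@@H](C2(C)C)[C@H]1C)[C@@H]1C[C@@H]2C[C@@H](C2(C)C)[C@H]1C
Why: Brown allylation through a chair transition state under reagent control should add the allyl group to one face of the enal carbonyl and set the carbinol C8 as (S).

Step 8
Reactants: 9 ethyl (5S,7S)-7-hydroxy-6-methylidene-5-{[(triethylsilyl)oxy]methyl}dec-9-enoate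
Product: 10 ethyl (5S,7S)-7-[(tert-butyldimethylsilyl)oxy]-6-methylidene-5-{[(triethylsilyl)oxy]methyl}dec-9-enoate
Conditions: t-BuMe2SiOTf, 2,6-lutidine, CH2Cl2, −78 °C
Reagents that add atoms: tert-butyldimethylsilyl triflate, CC(C)(C)[Si](C)(C)OS(=O)(=O)C(F)(F)F
Why: Silylation of the hindered secondary allylic alcohol with the silyl triflate gives a TBS ether that should survive the two later TES removals (steps 12 and 15).

Step 9
Reactants: 10 ethyl (5S,7S)-7-[(tert-butyldimethylsilyl)oxy]-6-methylidene-5-{[(triethylsilyl)oxy]methyl}dec-9-enoate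
Product: 11 ethyl (5S,7S)-7-[(tert-butyldimethylsilyl)oxy]-10-methyl-6-methylidene-5-{[(triethylsilyl)oxy]methyl}undec-9-enoate
Conditions: 2-methyl-2-butene (excess), second-generation Grubbs catalyst (H2IMes)(PCy3)Cl2Ru=CHPh (5 mol%), CH2Cl2, 40 °C
Reagents that add atoms: 2-methyl-2-butene, CC=C(C)C
Why: Olefin cross-metathesis should convert only the monosubstituted alkene into the prenyl-type C10=C11 alkene, because the hindered 1,1-disubstituted C7=C14 alkene does not engage the ruthenium carbene.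

Step 10
Reactants: 11 ethyl (5S,7S)-7-[(tert-butyldimethylsilyl)oxy]-10-methyl-6-methylidene-5-{[(triethylsilyl)oxy]methyl}undec-9-enoate
Product: 12 (5S,7S)-7-[(tert-butyldimethylsilyl)oxy]-10-methyl-6-methylidene-5-{[(triethylsilyl)oxy]methyl}undec-9-enal
Conditions: i-Bu2AlH (1.1 equiv), CH2Cl2, −78 °C; then MeOH, aq. potassium sodium tartrate
Reagents that add atoms: none
Why: Partial reduction of the ester with i-Bu2AlH at −78 °C should stop at the aluminium hemiacetal, which releases the C5 aldehyde on work-up.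

Step 11
Reactants: 12 (5S,7S)-7-[(tert-butyldimethylsilyl)oxy]-10-methyl-6-methylidene-5-{[(triethylsilyl)oxy]methyl}undec-9-enal
Product: 13 (5S,7S)-7-[(tert-butyldimethylsilyl)oxy]-10-methyl-2,6-dimethylidene-5-{[(triethylsilyl)oxy]methyl}undec-9-enal
Conditions: 37% aq. CH2O, pyrrolidine (10 mol%), 4-(dimethylamino)benzoic acid (20 mol%), CH2Cl2, 40 °C
Reagents that add atoms: formaldehyde, C=O
Why: A second aldehyde α-methylenation (Mannich condensation and elimination) installs C15 on C4 and creates the 2-substituted acrolein that is the chromium acceptor of the key step.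

Step 12
Reactants: 13 (5S,7S)-7-[(tert-butyldimethylsilyl)oxy]-10-methyl-2,6-dimethylidene-5-{[(triethylsilyl)oxy]methyl}undec-9-enal
Product: 14 (2S)-2-{(3S)-3-[(tert-butyldimethylsilyl)oxy]-6-methylhepta-1,5-dien-2-yl}-5-methylidenehexanedial
Conditions: (COCl)2, DMSO, CH2Cl2, −78 → −40 °C; then i-Pr2NEt, −78 → −30 °C; used at once
Reagents that add atoms: none
Why: Swern oxidation converts a primary triethylsilyl ether directly into the aldehyde while the secondary TBS ether stays, so the epimerisable C1 aldehyde exists only in the intermediate that is cyclised immediately.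

Step 13
Reactants: 14 (2S)-2-{(3S)-3-[(tert-butyldimethylsilyl)oxy]-6-methylhepta-1,5-dien-2-yl}-5-methylidenehexanedial
Product: 16 (1R,2S,6S)-6-{(3S)-3-[(tert-butyldimethylsilyl)oxy]-6-methylhepta-1,5-dien-2-yl}-3-methylidene-2-[(triethylsilyl)oxy]cyclohexan-1-ol, via allylchromium species 15 (not isolated)
Conditions: CrCl2 (6 equiv), Et3SiCl (3 equiv), DMF, 0 °C → rt, slow addition of 14 (0.005 M final)
Reagents that add atoms: chlorotriethylsilane, CC[Si](Cl)(CC)CC
Why: Proposed new method: CrCl2 should reduce only the conjugated 2-substituted acrolein of 14 (a saturated aldehyde is not reduced by divalent chromium), Et3SiCl caps the oxygen, and the γ-siloxyallylchromium 15 (trivalent chromium, metal on the unsubstituted terminus C15) then adds through its oxygen-bearing γ-carbon C5 to the tethered aldehyde C6, forming the C5–C6 bond by an allylmetal (SE2′) carbonyl addition. The closest known reactions are the intermolecular CrCl2/R3SiCl cross-pinacol-type coupling of enals with aldehydes and intramolecular Nozaki–Hiyama–Kishi allylations of 2-(halomethyl)allyl aldehydes to 3-methylenecycloalkanols; the ring-closing combination of the two is what is new. The six-membered ring closes in a 6-(enolendo)-exo-trig mode with the allyl terminus C15 left exocyclic, which allows the usual metal-bridged six-membered transition state as one ring of a chair–chair bicyclo[3.3.1] array. C6 is controlled by C1: the C6–O–Cr bond has to be axial on the forming carbocycle to reach the metal while the branched C1 substituent stays equatorial, so the new hydroxyl should come out cis to the side chain, the contra-steric relationship that a ketone reduction or a dihydroxylation would not deliver. C5 is expected cis to C6–O (siloxy group turned toward the loose chromium-containing ring), but it is not relied upon because C5 is re-set in steps 15 to 17. The step needs chemoselectivity between the two aldehydes (secured by conjugation of only one), attack at C5 and not C15 (secured by the position of chromium) and suppression of intermolecular coupling (slow addition at high dilution).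

Step 14
Reactants: 16 (1R,2S,6S)-6-{(3S)-3-[(tert-butyldimethylsilyl)oxy]-6-methylhepta-1,5-dien-2-yl}-3-methylidene-2-[(triethylsilyl)oxy]cyclohexan-1-ol
Product: 17 (1R,2S,6S)-6-{(3S)-3-[(tert-butyldimethylsilyl)oxy]-6-methylhepta-1,5-dien-2-yl}-3-methylidene-2-[(triethylsilyl)oxy]cyclohexyl acetate
Conditions: Ac2O, pyridine, DMAP (cat.), CH2Cl2, rt
Reagents that add atoms: acetic anhydride, CC(=O)OC(C)=O
Why: DMAP-catalysed acetylation of the only free hydroxyl installs the C6 acetate of the target with retention.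

Step 15
Reactants: 17 (1R,2S,6S)-6-{(3S)-3-[(tert-butyldimethylsilyl)oxy]-6-methylhepta-1,5-dien-2-yl}-3-methylidene-2-[(triethylsilyl)oxy]cyclohexyl acetate
Product: 19 (1R,6S)-6-{(3S)-3-[(tert-butyldimethylsilyl)oxy]-6-methylhepta-1,5-dien-2-yl}-3-methylidene-2-oxocyclohexyl acetate, via allylic alcohol 18 (not isolated)
Conditions: IBX (3 equiv), DMSO, rt
Reagents that add atoms: none
Why: IBX in DMSO cleaves the triethylsilyl ether and oxidises the liberated allylic alcohol in the same flask (oxidative desilylation) while TBS ether and acetate stay, which deliberately erases C5 to allow the alkene shift.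

Step 16
Reactants: 19 (1R,6S)-6-{(3S)-3-[(tert-butyldimethylsilyl)oxy]-6-methylhepta-1,5-dien-2-yl}-3-methylidene-2-oxocyclohexyl acetate
Product: 20 (1R,6S)-6-{(3S)-3-[(tert-butyldimethylsilyl)oxy]-6-methylhepta-1,5-dien-2-yl}-3-methyl-2-oxocyclohex-3-en-1-yl acetate
Conditions: RhCl3·3H2O (5 mol%), EtOH, 70 °C
Reagents that add atoms: none
Why: Rhodium-hydride-catalysed exo-to-endo enone isomerisation should move the methylene into the ring to the conjugated trisubstituted enone (the thermodynamic sink), the C5 carbonyl blocking migration toward oxygen, so that C15 becomes the ring methyl.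

Step 17
Reactants: 20 (1R,6S)-6-{(3S)-3-[(tert-butyldimethylsilyl)oxy]-6-methylhepta-1,5-dien-2-yl}-3-methyl-2-oxocyclohex-3-en-1-yl acetate
Product: 21 (1R,2S,6S)-6-{(3S)-3-[(tert-butyldimethylsilyl)oxy]-6-methylhepta-1,5-dien-2-yl}-2-hydroxy-3-methylcyclohex-3-en-1-yl acetate
Conditions: NaBH4, CeCl3·7H2O, MeOH, −78 °C
Reagents that add atoms: none
Why: Luche 1,2-reduction, with axial hydride delivery anti to the pseudo-axial C6 acetoxy group (Felkin–Anh and steric control, as in the reduction of carvone to cis-carveol), should set the C5 hydroxyl cis to the acetate and to the side chain.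

Step 18
Reactants: 21 (1R,2S,6S)-6-{(3S)-3-[(tert-butyldimethylsilyl)oxy]-6-methylhepta-1,5-dien-2-yl}-2-hydroxy-3-methylcyclohex-3-en-1-yl acetate
Product: 22 (1R,2R,3R,4S,6S)-4-{(3S)-3-[(tert-butyldimethylsilyl)oxy]-6-methylhepta-1,5-dien-2-yl}-2-hydroxy-1-methyl-7-oxabicyclo[4.1.0]heptan-3-yl acetate
Conditions: VO(acac)2 (5 mol%), t-BuOOH, CH2Cl2, 0 °C → rt
Reagents that add atoms: tert-butyl hydroperoxide, CC(C)(C)OO
Why: Vanadium-catalysed hydroxyl-directed epoxidation delivers oxygen syn to the C5 hydroxyl and only to the allylic-alcohol alkene (the other alkenes carry no free hydroxyl), which should set C3 and C4 cis to all other ring substituents.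

Step 19
Reactants: 22 (1R,2R,3R,4S,6S)-4-{(3S)-3-[(tert-butyldimethylsilyl)oxy]-6-methylhepta-1,5-dien-2-yl}-2-hydroxy-1-methyl-7-oxabicyclo[4.1.0]heptan-3-yl acetate
Product: 23 (1R,2R,3R,4S,6S)-2-hydroxy-4-[(3S)-3-hydroxy-6-methylhepta-1,5-dien-2-yl]-1-methyl-7-oxabicyclo[4.1.0]heptan-3-yl acetate
Conditions: Bu4NF, AcOH (1:1), THF, rt
Reagents that add atoms: none
Why: Fluoride desilylation buffered with acetic acid frees the C8 alcohol while the buffer is meant to suppress 1,2-acetyl migration and epoxide opening.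

Step 20
Reactants: 23 (1R,2R,3R,4S,6S)-2-hydroxy-4-[(3S)-3-hydroxy-6-methylhepta-1,5-dien-2-yl]-1-methyl-7-oxabicyclo[4.1.0]heptan-3-yl acetate
Product: 24 (1S,2R,3R,4S,6S)-3-acetoxy-1-methyl-4-{(3S)-6-methyl-3-[(Z)-2-methylbut-2-enoyloxy]hepta-1,5-dien-2-yl}-7-oxabicyclo[4.1.0]heptan-2-yl (Z)-2-methylbut-2-enoate
Conditions: angelic acid, 2,4,6-trichlorobenzoyl chloride, Et3N, toluene, rt; then 23, 75 °C
Reagents that add atoms: angelic acid [(Z)-2-methylbut-2-enoic acid], C/C=C(/C)C(=O)O
Why: Yamaguchi-type esterification with the preformed mixed anhydride of angelic acid, run without DMAP to preserve the (Z)-geometry, should acylate both secondary alcohols with retention at C5 and C8.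

Step 21
Reactants: 24 (1S,2R,3R,4S,6S)-3-acetoxy-1-methyl-4-{(3S)-6-methyl-3-[(Z)-2-methylbut-2-enoyloxy]hepta-1,5-dien-2-yl}-7-oxabicyclo[4.1.0]heptan-2-yl (Z)-2-methylbut-2-enoate
Product: 25 CNP0118696.1, (1S,2R,3R,4S,6S)-3-acetoxy-4-{(3S)-4-[(2S)-3,3-dimethyloxiran-2-yl]-3-[(Z)-2-methylbut-2-enoyloxy]but-1-en-2-yl}-1-methyl-7-oxabicyclo[4.1.0]heptan-2-yl (Z)-2-methylbut-2-enoate
Conditions: L-fructose-derived Shi ketone (30 mol%), Oxone (2KHSO5·KHSO4·K2SO4), K2CO3, Bu4NHSO4, MeCN/CH2(OMe)2/aq. Na2B4O7 buffer, 0 °C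
Reagents that add atoms: potassium peroxymonosulfate (active component of Oxone), [K+].OOS(=O)(=O)[O-]
Why: Shi asymmetric epoxidation, in which the chiral dioxirane should attack only the electron-rich trisubstituted C10=C11 alkene through a spiro transition state, sets C10 as (S) under catalyst control (the enantiomeric ketone would give the (R)-epoxide).

**Compound list**

1 | (R)-4-benzyl-1,3-oxazolidin-2-one | O=C1N[C@H](Cc2ccccc2)CO1 | starting material
2 | ethyl 6-chloro-6-oxohexanoate | CCOC(=O)CCCCC(Cl)=O | starting material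
3 | ethyl 6-[(4R)-4-benzyl-2-oxo-1,3-oxazolidin-3-yl]-6-oxohexanoate | CCOC(=O)CCCCC(=O)N1[C@H](Cc2ccccc2)COC1=O | intermediate
4 | ethyl (5S)-5-{[(4R)-4-benzyl-2-oxo-1,3-oxazolidin-3-yl]carbonyl}oct-7-enoate | C=CC[C@@H](C(=O)N1[C@H](Cc2ccccc2)COC1=O)CCCC(=O)OCC | intermediate
5 | ethyl (5S)-5-(hydroxymethyl)oct-7-enoate | C=CC[C@@H](CO)CCCC(=O)OCC | intermediate
6 | ethyl (5S)-5-{[(triethylsilyl)oxy]methyl}oct-7-enoate | C=CC[C@@H](CO[Si](CC)(CC)CC)CCCC(=O)OCC | intermediate
7 | ethyl (5S)-7-oxo-5-{[(triethylsilyl)oxy]methyl}heptanoate | O=CC[C@@H](CO[Si](CC)(CC)CC)CCCC(=O)OCC | intermediate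
8 | ethyl (5S)-6-formyl-5-{[(triethylsilyl)oxy]methyl}hept-6-enoate | C=C(C=O)[C@@H](CO[Si](CC)(CC)CC)CCCC(=O)OCC | intermediate
9 | ethyl (5S,7S)-7-hydroxy-6-methylidene-5-{[(triethylsilyl)oxy]methyl}dec-9-enoate | C=C([C@H](CC=C)O)[C@@H](CO[Si](CC)(CC)CC)CCCC(=O)OCC | intermediate
10 | ethyl (5S,7S)-7-[(tert-butyldimethylsilyl)oxy]-6-methylidene-5-{[(triethylsilyl)oxy]methyl}dec-9-enoate | C=C([C@H](CC=C)O[Si](C)(C)C(C)(C)C)[C@@H](CO[Si](CC)(CC)CC)CCCC(=O)OCC | intermediate
11 | ethyl (5S,7S)-7-[(tert-butyldimethylsilyl)oxy]-10-methyl-6-methylidene-5-{[(triethylsilyl)oxy]methyl}undec-9-enoate | C=C([C@H](CC=C(C)C)O[Si](C)(C)C(C)(C)C)[C@@H](CO[Si](CC)(CC)CC)CCCC(=O)OCC | intermediate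
12 | (5S,7S)-7-[(tert-butyldimethylsilyl)oxy]-10-methyl-6-methylidene-5-{[(triethylsilyl)oxy]methyl}undec-9-enal | C=C([C@H](CC=C(C)C)O[Si](C)(C)C(C)(C)C)[C@@H](CO[Si](CC)(CC)CC)CCCC=O | intermediate
13 | (5S,7S)-7-[(tert-butyldimethylsilyl)oxy]-10-methyl-2,6-dimethylidene-5-{[(triethylsilyl)oxy]methyl}undec-9-enal | C=C([C@H](CC=C(C)C)O[Si](C)(C)C(C)(C)C)[C@@H](CO[Si](CC)(CC)CC)CCC(=C)C=O | intermediate
14 | (2S)-2-{(3S)-3-[(tert-butyldimethylsilyl)oxy]-6-methylhepta-1,5-dien-2-yl}-5-methylidenehexanedial | C=C([C@H](CC=C(C)C)O[Si](C)(C)C(C)(C)C)[C@@H](C=O)CCC(=C)C=O | intermediate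
15 | γ-(triethylsilyloxy)allylchromium dichloride formed from 14 (trivalent chromium; not isolated) | Cl[Cr](Cl)CC(=CO[Si](CC)(CC)CC)CC[C@H](C=O)C(=C)[C@H](CC=C(C)C)O[Si](C)(C)C(C)(C)C | intermediate
16 | (1R,2S,6S)-6-{(3S)-3-[(tert-butyldimethylsilyl)oxy]-6-methylhepta-1,5-dien-2-yl}-3-methylidene-2-[(triethylsilyl)oxy]cyclohexan-1-ol | C=C([C@H](CC=C(C)C)O[Si](C)(C)C(C)(C)C)[C@@H]1CCC(=C)[C@H](O[Si](CC)(CC)CC)[C@@H]1O | intermediate
17 | (1R,2S,6S)-6-{(3S)-3-[(tert-butyldimethylsilyl)oxy]-6-methylhepta-1,5-dien-2-yl}-3-methylidene-2-[(triethylsilyl)oxy]cyclohexyl acetate | C=C([C@H](CC=C(C)C)O[Si](C)(C)C(C)(C)C)[C@@H]1CCC(=C)[C@H](O[Si](CC)(CC)CC)[C@@H]1OC(C)=O | intermediate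
18 | (1R,2S,6S)-6-{(3S)-3-[(tert-butyldimethylsilyl)oxy]-6-methylhepta-1,5-dien-2-yl}-2-hydroxy-3-methylidenecyclohexyl acetate (not isolated) | C=C([C@H](CC=C(C)C)O[Si](C)(C)C(C)(C)C)[C@@H]1CCC(=C)[C@H](O)[C@@H]1OC(C)=O | intermediate
19 | (1R,6S)-6-{(3S)-3-[(tert-butyldimethylsilyl)oxy]-6-methylhepta-1,5-dien-2-yl}-3-methylidene-2-oxocyclohexyl acetate | C=C([C@H](CC=C(C)C)O[Si](C)(C)C(C)(C)C)[C@@H]1CCC(=C)C(=O)[C@@H]1OC(C)=O | intermediate
20 | (1R,6S)-6-{(3S)-3-[(tert-butyldimethylsilyl)oxy]-6-methylhepta-1,5-dien-2-yl}-3-methyl-2-oxocyclohex-3-en-1-yl acetate | C=C([C@H](CC=C(C)C)O[Si](C)(C)C(C)(C)C)[C@@H]1CC=C(C)C(=O)[C@@H]1OC(C)=O | intermediate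
21 | (1R,2S,6S)-6-{(3S)-3-[(tert-butyldimethylsilyl)oxy]-6-methylhepta-1,5-dien-2-yl}-2-hydroxy-3-methylcyclohex-3-en-1-yl acetate | C=C([C@H](CC=C(C)C)O[Si](C)(C)C(C)(C)C)[C@@H]1CC=C(C)[C@H](O)[C@@H]1OC(C)=O | intermediate
22 | (1R,2R,3R,4S,6S)-4-{(3S)-3-[(tert-butyldimethylsilyl)oxy]-6-methylhepta-1,5-dien-2-yl}-2-hydroxy-1-methyl-7-oxabicyclo[4.1.0]heptan-3-yl acetate | C=C([C@H](CC=C(C)C)O[Si](C)(C)C(C)(C)C)[C@@H]1C[C@@H]2O[C@]2(C)[C@H](O)[C@@H]1OC(C)=O | intermediate
23 | (1R,2R,3R,4S,6S)-2-hydroxy-4-[(3S)-3-hydroxy-6-methylhepta-1,5-dien-2-yl]-1-methyl-7-oxabicyclo[4.1.0]heptan-3-yl acetate | C=C([C@H](CC=C(C)C)O)[C@@H]1C[C@@H]2O[C@]2(C)[C@H](O)[C@@H]1OC(C)=O | intermediate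
24 | (1S,2R,3R,4S,6S)-3-acetoxy-1-methyl-4-{(3S)-6-methyl-3-[(Z)-2-methylbut-2-enoyloxy]hepta-1,5-dien-2-yl}-7-oxabicyclo[4.1.0]heptan-2-yl (Z)-2-methylbut-2-enoate | C=C([C@H](CC=C(C)C)OC(=O)/C(C)=C\C)[C@@H]1C[C@@H]2O[C@]2(C)[C@H](OC(=O)/C(C)=C\C)[C@@H]1OC(C)=O | intermediate
25 | CNP0118696.1, (1S,2R,3R,4S,6S)-3-acetoxy-4-{(3S)-4-[(2S)-3,3-dimethyloxiran-2-yl]-3-[(Z)-2-methylbut-2-enoyloxy]but-1-en-2-yl}-1-methyl-7-oxabicyclo[4.1.0]heptan-2-yl (Z)-2-methylbut-2-enoate | C=C([C@H](C[C@@H]1OC1(C)C)OC(=O)/C(C)=C\C)[C@@H]1C[C@@H]2O[C@]2(C)[C@H](OC(=O)/C(C)=C\C)[C@@H]1OC(C)=O | target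

**Step count and risks**

Total step count: 21. Longest linear sequence: 21 steps (the route is linear from 1 and 2).

Steps most likely to fail:

Step 13 (proposed new method). The allylchromium may be protonated or couple intermolecularly before it cyclises, or closure through a competing boat transition state may erode the cis relationship between C1 and C6.

Step 16. The rhodium hydride may also migrate the 1,1-disubstituted side-chain alkene toward the silyl ether, and traces of acid may cause loss of the TBS group or epimerisation next to the ketone. The fallback replaces isomerisation by a conjugate reduction and dehydrogenation pair and sets out from 19. A 1,4-hydrosilylation that touches only the enone (RhCl(PPh3)3 cat., Et3SiH, toluene, 50 °C) should give the silyl enol ether (1R,6S)-6-{(3S)-3-[(tert-butyldimethylsilyl)oxy]-6-methylhepta-1,5-dien-2-yl}-3-methyl-2-[(triethylsilyl)oxy]cyclohex-2-en-1-yl acetate F1. Saegusa–Ito oxidation (Pd(OAc)2, MeCN, rt) then places the double bond in the ring and comes back to the route at 20.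

Step 20. Geometric isomerisation of the angelate to the tiglate, incomplete acylation of the hindered C5 hydroxyl, or 1,2-acetyl migration under the basic conditions may occur. The fallback builds the (Z)-alkenes on the ester instead of transferring a preformed angeloyl group and sets out from 23. Both hydroxyls are acylated with 2-[bis(2,2,2-trifluoroethoxy)phosphoryl]propanoic acid (DCC, DMAP, CH2Cl2) to give the bis(phosphonate) (1S,2R,3R,4S,6S)-3-acetoxy-4-[(3S)-3-{2-[bis(2,2,2-trifluoroethoxy)phosphoryl]propanoyloxy}-6-methylhepta-1,5-dien-2-yl]-1-methyl-7-oxabicyclo[4.1.0]heptan-2-yl 2-[bis(2,2,2-trifluoroethoxy)phosphoryl]propanoate F2 (epimers at the phosphonate carbons). A double Still–Gennari olefination with acetaldehyde (KN(SiMe3)2, 18-crown-6, THF, −78 °C) should form both (Z)-2-methylbut-2-enoates and comes back to the route at 24.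

Further compounds
F1 | step 16 | (1R,6S)-6-{(3S)-3-[(tert-butyldimethylsilyl)oxy]-6-methylhepta-1,5-dien-2-yl}-3-methyl-2-[(triethylsilyl)oxy]cyclohex-2-en-1-yl acetate | C=C([C@H](CC=C(C)C)O[Si](C)(C)C(C)(C)C)[C@@H]1CCC(C)=C(O[Si](CC)(CC)CC)[C@@H]1OC(C)=O
F2 | step 20 | (1S,2R,3R,4S,6S)-3-acetoxy-4-[(3S)-3-{2-[bis(2,2,2-trifluoroethoxy)phosphoryl]propanoyloxy}-6-methylhepta-1,5-dien-2-yl]-1-methyl-7-oxabicyclo[4.1.0]heptan-2-yl 2-[bis(2,2,2-trifluoroethoxy)phosphoryl]propanoate | C=C([C@H](CC=C(C)C)OC(=O)C(C)P(=O)(OCC(F)(F)F)OCC(F)(F)F)[C@@H]1C[C@@H]2O[C@]2(C)[C@H](OC(=O)C(C)P(=O)(OCC(F)(F)F)OCC(F)(F)F)[C@@H]1OC(C)=O
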